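## The problem

The target 22 is a flat, achiral 3-methoxyflavone, so no stereocentre has to be set. The stereocentres that appear on the way (C3 of an open-chain diketone, C2 and C3 of a cyclic hemiketal) are transient, control nothing and vanish when ring C becomes aromatic. The real task is to tell eight oxygen atoms apart: free hydroxyls at C5, C7, C2' and C4' against methyl ethers at C3, C6, C8 and C5'. Ring A is fully substituted, with oxygen on C5, C6, C7, C8 and C8a in the alternating order OH, OMe, OH, OMe, O1. C4a is its only position bonded to carbon, so the C4a–C4 bond has to be made between two ortho oxygen substituents. The C2' oxygen of ring B sits where it could close a pyranone onto C4 in the wrong direction, so it must stay masked while O1–C2 is formed. The free polyphenol oxidises in air under basic conditions, the 4-pyranone opens with hydroxide or alkoxide, and strong Lewis acids strip methyl ethers next to the carbonyl, so the closing steps must be mild. Two features allow a short convergent answer. C4 is a carbonyl carbon bonded only to the aryl carbon C4a and to the methoxylated C3, which is the footprint of carbon monoxide placed between an aryl halide and an enolate. Ring A, with O1 regarded as a hydroxyl, is mirror-symmetric about the line through C4a and C7, so C4a is the single free carbon of a symmetric arene and either ortho oxygen can become O1.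

## Retrosynthesis

22 from 21. The three benzyl C–O bonds at C7, C2' and C4' are cut last. Benzyl ethers survive base, organolithium reagents, palladium catalysis and methanolic acid, and they leave under neutral hydrogenolysis, which suits an oxidation-prone polyphenol. The fourth phenol (C5–OH) is already free in 21 and is tamed by its hydrogen bond to the C4 carbonyl. The forward step must spare the C2–C3 double bond and the four methyl ethers.

21 from 18. Ring C is opened at O1–C2, which leads back through hemiketal 20 and diphenol 19 to the 1,3-diketone 18, in which the C5 and C8a oxygens are methoxymethyl ethers. Cutting O1–C2 and not O1–C8a keeps the heteroatom on ring A from the start, so ring closure is a spontaneous carbonyl addition and not a metal-mediated aryl C–O coupling. The two ortho oxygens of ring A are equivalent, so the closure has no regiochemical side. The forward step asks for one thing: the acetal-type ethers on ring A must fall under acid while the C2' benzyl ether stays, which is why ring A carries methoxymethyl groups and ring B benzyl groups.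

18 from 7, 17 and 16. The C4a–C4 and C4–C3 bonds are cut together, returning aryl iodide 7, carbon monoxide 17 and methoxymethyl ketone 16. The neighbouring cuts keep C4 on one ring. Cutting only C4–C3 demands acyl substitution at a benzoate flanked by two ortho oxygens, which is slow. Cutting C2–C3 first needs C-acylation of the pentaoxygenated ring and then separate handling of its two ortho oxygens. With 17 as C4, the crowded C4a–C4 bond is made by migratory insertion at palladium, a step that ortho substitution accelerates, and the acyl transfer occurs at the metal. The precursors are two arenes of similar size, each five steps from a commodity chemical. The forward reaction must acylate the enolate of 16 at carbon, not at oxygen, must not arylate it directly, and must tolerate the acetal and benzyl ethers.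

7 from 5 and 4. The C4a–I bond is cut to the bis(methoxymethyl) ether 5 by way of aryllithium 6. The hydrogen between two methoxymethoxy groups is the classic site of directed ortho-lithiation and is the only ring hydrogen of 5, so the iodide is placed without choice. Electrophilic iodination of the free resorcinol 4 is the neighbouring option and is kept in reserve, because it exposes an electron-rich phenol to an oxidant. Removing the two acetal groups from 5 gives 4. The lithiation must leave the benzylic CH2 of the C7 ether untouched.

4 from 3, 2 and 1. The two phenolic C–O bonds of 4 (future C5–O and C8a–O1) are traced to the C–Br bonds of dibromide 3, these to C–H bonds of benzyl ether 2, and 2 to syringol 1. Compound 1 already holds the C7 oxygen between the C6 and C8 methoxy groups. The two missing oxygens are wanted exactly where a 1,2,3-trioxygenated benzene is brominated, ortho to one methoxy group and para to the other. Because 2 is symmetric, double bromination and double hydroxylation each have one possible product.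

16 from 13 and 14. The aryl–carbonyl bond (C1'–C2 of the target) is cut into aryl bromide 13 and amide 14, joined through aryllithium 15. Amide 14 brings C2, C3 and the C3 methoxy group in one piece, and acylation of an aryllithium by an N-methoxy-N-methylamide stops at the ketone. The neighbouring cut, Friedel–Crafts acylation of arene 12, would place a Lewis acid beside a benzyl ether ortho to the new carbonyl, the arrangement most prone to debenzylation, so it is held back as a reserve.

13 from 12, 11, 9 and 8. The C–Br bond of 13 goes back to arene 12, the O–CH3 bond of 12 to phenol 11, and the phenolic oxygen of 11 to the formyl group of aldehyde 9 through formate 10. Aldehyde 9 goes back to 2,4-dihydroxybenzaldehyde 8 by two O-benzyl cuts. Compound 8 fixes the 1,3-relation of the C2' and C4' oxygens. Its formyl group is a masked C5' oxygen that is unveiled only after both phenols are benzylated, so the hydroxyl that appears is unambiguously the one to methylate. Bromination of 12 is asked to occur para to one benzyloxy group and ortho to the other, which is the future C1'.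

## Roads not taken

Alternative 1: Ring A would be built last, by cutting C8–C8a and, one step earlier, C4a–C5. Ring C with ring B attached would be metalated at C5 and added to the mixed squarate A3, and the resulting 4-hydroxycyclobutenone A2 would be heated. Electrocyclic opening gives a dienylketene whose ketene carbon closes onto pyranone C6, and tautomerisation delivers hydroquinone A1.
- Merits: no polyoxygenated benzene has to be functionalised. Every ring A oxygen of A1 is chemically distinct (chelated C5–OH, free C8–OH, methyl ether at C6, tert-butyl ether at C7), so the C8 hydroxyl should be methylated selectively.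
- Weak points: the addition to A3 must choose between two carbonyl groups that differ only in the size of the neighbouring alkoxy group, and the wrong choice transposes the C6 and C7 substituents. A 4-pyranone metalated next to its carbonyl and carrying a free C6–H is a delicate nucleophile. Three further steps (O-methylation, tert-butyl removal, debenzylation) follow A1.
- Comparison: this road differentiates the ring A oxygens more elegantly and is independent of aromatic substitution, whereas the plan adopted here spends five steps on iodide 7. Against that, the adopted plan sets the symmetry of ring A, which removes every regiochemical decision, and a key step of an established reaction type.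

Alternative 2: O1–C8a, C4a–C4 and O1–C2 would be cut at once. The aryne released from silyl triflate A5 by CsF inserts into the C–O bond of the caesium acrylate A6. The resulting ortho-acyl phenoxide then displaces methoxide at C2 to give flavone A4.
- Merits: three bonds and ring C in one operation, the most convergent of the four plans. The regiochemistry of addition to the 3-alkoxyaryne is correct, since oxygen adds remote from the alkoxy group and the acyl group ends next to it.
- Weak points: A4 carries hydrogen at C8. An aryne precursor oxygenated at all four remaining positions would be hard to make, so the C8 methoxy group must be added to the finished flavone by halogenation or oxidation and then methylation, in competition with the electron-rich ring B. The tetrasubstituted acrylate A6 also costs several steps.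
- Comparison: this road reaches the flavone core in fewer steps, a real advantage. It stops one oxygen short, however, and the late C8 oxygenation is exactly the regiochemical problem that the adopted plan avoids by starting from a ring A that already holds all five oxygens.

Alternative 3: Only O1–C8a would be cut. The dibromo diketone A8, from ketone 16 and aroyl chloride A9, is closed with CuI and K2CO3. The enol oxygen of the ring B carbonyl displaces one of two equivalent ortho bromides to give bromoflavone A7.
- Merits: the same symmetry argument applies. The ring A piece A9 is probably shorter to make than 7, and no carbon monoxide is handled.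
- Weak points: A8 needs acyl substitution at an aroyl chloride flanked by two ortho bromides. The copper-mediated closure must occur at a C–Br bond between an acyl and a methoxy group on an electron-rich ring. The remaining C5–Br of A7 must be turned into C5–OH on the finished flavone, under hydroxide or alkoxide conditions that the pyranone tolerates poorly.
- Comparison: in length to ring A and in operational simplicity this road is at least as good. The adopted plan sets against it that both ring A oxygens are in place before the fragments meet, that ring closure is an uncatalysed hemiketalisation, and that no carbon–halogen bond is carried into the flavone.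

Key step: step 11

## Route

Assumption: N,2-dimethoxy-N-methylacetamide 14 is taken as a catalogue reagent; were it not, one amidation of methoxyacetyl chloride with N,O-dimethylhydroxylamine would supply it.

Step 1
Reactants: 1 2,6-dimethoxyphenol (syringol)
Product: 2 2-(benzyloxy)-1,3-dimethoxybenzene
Conditions: BnBr, K2CO3, DMF, 60 °C
Reagents that add atoms: benzyl bromide, BrCc1ccccc1
Why: Williamson etherification; the phenol between two methoxy groups is acidic enough for K2CO3 and alkylates cleanly in DMF.

Step 2
Reactants: 2 2-(benzyloxy)-1,3-dimethoxybenzene
Product: 3 3-(benzyloxy)-1,5-dibromo-2,4-dimethoxybenzene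
Conditions: NBS (2.2 equiv), MeCN, rt to 40 °C
Reagents that add atoms: N-bromosuccinimide, O=C1CCC(=O)N1Br
Why: Electrophilic aromatic bromination; each outer methoxy group directs ortho and para, so the first bromine should enter C4 and the second the equivalent C6, whereas C5 is activated only by the twisted central benzyloxy group.

Step 3
Reactants: 3 3-(benzyloxy)-1,5-dibromo-2,4-dimethoxybenzene
Product: 4 5-(benzyloxy)-4,6-dimethoxybenzene-1,3-diol
Conditions: Pd2(dba)3 (2 mol%), tBuXPhos (8 mol%), KOH, 1,4-dioxane/H2O, 100 °C; then aq HCl
Reagents that add atoms: potassium hydroxide, [K+].[OH-]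
Why: Palladium-catalysed hydroxylation of aryl bromides (C–O cross-coupling with hydroxide) under a bulky biarylphosphine; each bromide has only one ortho substituent, and the phenoxide formed first is meta to the remaining bromide, so it should not retard the second coupling by resonance.

Step 4
Reactants: 4 5-(benzyloxy)-4,6-dimethoxybenzene-1,3-diol
Product: 5 3-(benzyloxy)-2,4-dimethoxy-1,5-bis(methoxymethoxy)benzene
Conditions: NaH, DMF, 0 °C; MOMCl, 0 °C to rt
Reagents that add atoms: chloromethyl methyl ether, COCCl
Why: O-alkylation of the bis-phenoxide with an alkoxymethyl chloride; each hydroxyl has a free ortho position, so both react readily.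

Step 5
Reactants: 5 3-(benzyloxy)-2,4-dimethoxy-1,5-bis(methoxymethoxy)benzene
Product: 7 5-(benzyloxy)-2-iodo-4,6-dimethoxy-1,3-bis(methoxymethoxy)benzene, via aryllithium 6 (not isolated)
Conditions: n-BuLi (1.1 equiv), THF, −20 to 0 °C; then I2, −78 °C to rt
Reagents that add atoms: iodine, II
Why: Directed ortho-metalation followed by iodination; the only ring hydrogen lies between two methoxymethoxy groups that both acidify it and chelate lithium, so metalation there should be much faster than at the benzylic CH2 when only a slight excess of base is used.

Step 6
Reactants: 8 2,4-dihydroxybenzaldehyde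
Product: 9 2,4-bis(benzyloxy)benzaldehyde
Conditions: BnBr (2.3 equiv), K2CO3, DMF, 70 °C
Reagents that add atoms: benzyl bromide, BrCc1ccccc1
Why: Double Williamson etherification; warming overcomes the hydrogen bond of the C2 hydroxyl to the formyl group.

Step 7
Reactants: 9 2,4-bis(benzyloxy)benzaldehyde
Product: 11 2,4-bis(benzyloxy)phenol, via aryl formate 10 (not isolated)
Conditions: mCPBA, CH2Cl2, 0 °C to rt; then K2CO3 (cat.), MeOH, rt
Reagents that add atoms: 3-chloroperoxybenzoic acid, OOC(=O)c1cccc(Cl)c1
Why: Baeyer–Villiger oxidation of an electron-rich benzaldehyde (Dakin-type); the aryl group with ortho and para alkoxy donors migrates in preference to hydrogen, and the formate is methanolysed in the same flask.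

Step 8
Reactants: 11 2,4-bis(benzyloxy)phenol
Product: 12 2,4-bis(benzyloxy)-1-methoxybenzene
Conditions: MeI, K2CO3, acetone, reflux
Reagents that add atoms: iodomethane, CI
Why: Williamson O-methylation of the only free phenol.

Step 9
Reactants: 12 2,4-bis(benzyloxy)-1-methoxybenzene
Product: 13 1,5-bis(benzyloxy)-2-bromo-4-methoxybenzene
Conditions: NBS (1.05 equiv), MeCN, 0 °C
Reagents that add atoms: N-bromosuccinimide, O=C1CCC(=O)N1Br
Why: Electrophilic aromatic bromination; C5 of 12 is para to one benzyloxy group and ortho to the other, whereas C3 is shielded between two benzyloxy groups and C6 is activated by the methoxy group alone.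

Step 10
Reactants: 13 1,5-bis(benzyloxy)-2-bromo-4-methoxybenzene; 14 N,2-dimethoxy-N-methylacetamide
Product: 16 1-[2,4-bis(benzyloxy)-5-methoxyphenyl]-2-methoxyethan-1-one, via aryllithium 15 (not isolated)
Conditions: n-BuLi, THF, −78 °C; 14, −78 to 0 °C; then 1 M HCl
Reagents that add atoms: none
Why: Bromine–lithium exchange followed by Weinreb ketone synthesis; the chelated tetrahedral adduct prevents a second addition, and the low temperature keeps the aryllithium ortho to a benzyloxy group intact.

Step 11
Reactants: 7 5-(benzyloxy)-2-iodo-4,6-dimethoxy-1,3-bis(methoxymethoxy)benzene; 16 1-[2,4-bis(benzyloxy)-5-methoxyphenyl]-2-methoxyethan-1-one; 17 carbon monoxide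
Product: 18 racemic 1-[4-(benzyloxy)-3,5-dimethoxy-2,6-bis(methoxymethoxy)phenyl]-3-[2,4-bis(benzyloxy)-5-methoxyphenyl]-2-methoxypropane-1,3-dione
Conditions: 16 (2.2 equiv), NaN(SiMe3)2 (2.1 equiv), THF, −78 to 0 °C; then 7, Pd(dba)2 (5 mol%), Xantphos (5 mol%), CO (1 atm, generated ex situ in a two-chamber vessel), 1,4-dioxane, 80 °C; then cold 0.5 M HCl
Reagents that add atoms: none
Why: This is a carbonylative alpha-arylation of a ketone, the known palladium-catalysed three-component coupling of aryl iodides, carbon monoxide and ketone enolates to 1,3-diketones. Zerovalent palladium carrying Xantphos inserts into the C4a–I bond of 7, and migratory insertion of 17 gives an aroylpalladium iodide, a step that relieves the crowding between the metal and the two flanking methoxymethoxy groups. The preformed sodium enolate of 16 displaces iodide at palladium, and reductive elimination from the acylpalladium enolate forms C4–C3. A second enolate equivalent deprotonates the product, so 18 leaves the cycle as a stabilised sodium diketonate that is not acylated again. No ring is closed. The new stereocentre at C3 is not controlled: 18 is racemic and enolisable, and this carbon becomes sp2 in step 12. The step needs C-acylation in preference to O-acylation and to direct alpha-arylation; the di-ortho-substituted arylpalladium is too hindered for direct C–C reductive elimination but takes up CO readily, the wide bite angle of Xantphos favours elimination from the acyl complex, and the chelated sodium enolate of the alpha-methoxy ketone reacts at carbon. Keeping the enolate in slight excess over the amide base avoids capture of the acylpalladium species by free NaN(SiMe3)2.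

Step 12
Reactants: 18 racemic 1-[4-(benzyloxy)-3,5-dimethoxy-2,6-bis(methoxymethoxy)phenyl]-3-[2,4-bis(benzyloxy)-5-methoxyphenyl]-2-methoxypropane-1,3-dione
Product: 21 7-(benzyloxy)-2-[2,4-bis(benzyloxy)-5-methoxyphenyl]-5-hydroxy-3,6,8-trimethoxy-4H-chromen-4-one, via diphenol diketone 19 (not isolated), via cyclic hemiketal 20 (not isolated)
Conditions: HCl (3 M in MeOH), THF, 55 °C
Reagents that add atoms: none
Why: Acidic acetal cleavage frees both ring A phenols, either of which (they are equivalent) adds to the ring B carbonyl to give the six-membered hemiketal, and acid-catalysed dehydration, driven by aromatisation of the 4-pyranone, completes a cyclodehydration of the Baker–Venkataraman type. The benzyl ethers, including the one at C2', should survive, so ring B cannot close in the opposite sense.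

Step 13
Reactants: 21 7-(benzyloxy)-2-[2,4-bis(benzyloxy)-5-methoxyphenyl]-5-hydroxy-3,6,8-trimethoxy-4H-chromen-4-one
Product: 22 5,7,2',4'-tetrahydroxy-3,6,8,5'-tetramethoxyflavone (5,7-dihydroxy-2-(2,4-dihydroxy-5-methoxyphenyl)-3,6,8-trimethoxy-4H-chromen-4-one)
Conditions: H2 (1 atm), Pd/C (10%), EtOAc/MeOH, rt
Reagents that add atoms: none
Why: Catalytic hydrogenolysis of three aryl benzyl ethers under neutral conditions; the tetrasubstituted C2–C3 double bond is part of a vinylogous ester and should not be reduced at atmospheric pressure.

## Compound list

1 | 2,6-dimethoxyphenol (syringol) | COc1cccc(OC)c1O | starting material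
2 | 2-(benzyloxy)-1,3-dimethoxybenzene | COc1cccc(OC)c1OCc1ccccc1 | intermediate
3 | 3-(benzyloxy)-1,5-dibromo-2,4-dimethoxybenzene | COc1c(Br)cc(Br)c(OC)c1OCc1ccccc1 | intermediate
4 | 5-(benzyloxy)-4,6-dimethoxybenzene-1,3-diol | COc1c(O)cc(O)c(OC)c1OCc1ccccc1 | intermediate
5 | 3-(benzyloxy)-2,4-dimethoxy-1,5-bis(methoxymethoxy)benzene | COCOc1cc(OCOC)c(OC)c(OCc2ccccc2)c1OC | intermediate
6 | [4-(benzyloxy)-3,5-dimethoxy-2,6-bis(methoxymethoxy)phenyl]lithium (not isolated) | [Li]c1c(OCOC)c(OC)c(OCc2ccccc2)c(OC)c1OCOC | intermediate
7 | 5-(benzyloxy)-2-iodo-4,6-dimethoxy-1,3-bis(methoxymethoxy)benzene | COCOc1c(I)c(OCOC)c(OC)c(OCc2ccccc2)c1OC | intermediate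
8 | 2,4-dihydroxybenzaldehyde | O=Cc1ccc(O)cc1O | starting material
9 | 2,4-bis(benzyloxy)benzaldehyde | O=Cc1ccc(OCc2ccccc2)cc1OCc1ccccc1 | intermediate
10 | 2,4-bis(benzyloxy)phenyl formate (not isolated) | O=COc1ccc(OCc2ccccc2)cc1OCc1ccccc1 | intermediate
11 | 2,4-bis(benzyloxy)phenol | Oc1ccc(OCc2ccccc2)cc1OCc1ccccc1 | intermediate
12 | 2,4-bis(benzyloxy)-1-methoxybenzene | COc1ccc(OCc2ccccc2)cc1OCc1ccccc1 | intermediate
13 | 1,5-bis(benzyloxy)-2-bromo-4-methoxybenzene | COc1cc(Br)c(OCc2ccccc2)cc1OCc1ccccc1 | intermediate
14 | N,2-dimethoxy-N-methylacetamide | COCC(=O)N(C)OC | starting material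
15 | [2,4-bis(benzyloxy)-5-methoxyphenyl]lithium (not isolated) | [Li]c1cc(OC)c(OCc2ccccc2)cc1OCc1ccccc1 | intermediate
16 | 1-[2,4-bis(benzyloxy)-5-methoxyphenyl]-2-methoxyethan-1-one | COCC(=O)c1cc(OC)c(OCc2ccccc2)cc1OCc1ccccc1 | intermediate
17 | carbon monoxide | [C-]#[O+] | starting material
18 | racemic 1-[4-(benzyloxy)-3,5-dimethoxy-2,6-bis(methoxymethoxy)phenyl]-3-[2,4-bis(benzyloxy)-5-methoxyphenyl]-2-methoxypropane-1,3-dione | COC(C(=O)c1c(OCOC)c(OC)c(OCc2ccccc2)c(OC)c1OCOC)C(=O)c1cc(OC)c(OCc2ccccc2)cc1OCc1ccccc1 | intermediate
19 | racemic 1-[4-(benzyloxy)-2,6-dihydroxy-3,5-dimethoxyphenyl]-3-[2,4-bis(benzyloxy)-5-methoxyphenyl]-2-methoxypropane-1,3-dione (not isolated) | COC(C(=O)c1c(O)c(OC)c(OCc2ccccc2)c(OC)c1O)C(=O)c1cc(OC)c(OCc2ccccc2)cc1OCc1ccccc1 | intermediate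
20 | 7-(benzyloxy)-2-[2,4-bis(benzyloxy)-5-methoxyphenyl]-2,5-dihydroxy-3,6,8-trimethoxy-2,3-dihydro-4H-chromen-4-one, mixture of racemic diastereomers at C2 and C3 (not isolated) | COC1C(=O)c2c(O)c(OC)c(OCc3ccccc3)c(OC)c2OC1(O)c1cc(OC)c(OCc2ccccc2)cc1OCc1ccccc1 | intermediate
21 | 7-(benzyloxy)-2-[2,4-bis(benzyloxy)-5-methoxyphenyl]-5-hydroxy-3,6,8-trimethoxy-4H-chromen-4-one | COc1cc(-c2oc3c(OC)c(OCc4ccccc4)c(OC)c(O)c3c(=O)c2OC)c(OCc2ccccc2)cc1OCc1ccccc1 | intermediate
22 | 5,7,2',4'-tetrahydroxy-3,6,8,5'-tetramethoxyflavone | COc1cc(-c2oc3c(OC)c(O)c(OC)c(O)c3c(=O)c2OC)c(O)cc1O | target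

## Step count and risks

Total: 13 steps. Longest linear sequence: 8 steps (steps 1 to 5 or steps 6 to 10, then steps 11 to 13).

Step 11 (key step). The acylpalladium intermediate may be captured at the enolate oxygen, or oxidative addition and CO insertion may stall at the crowded, electron-rich C4a–I bond, leading to hydrodeiodination while the enolate self-condenses at 80 °C. The fallback separates the two bond formations and sets out from 5. Lithiation as in step 5 (through 6) and a quench with N,N-dimethylformamide should give 4-(benzyloxy)-3,5-dimethoxy-2,6-bis(methoxymethoxy)benzaldehyde F1. Aldol addition of the lithium enolate of 16 (LiN(SiMe3)2, THF, −78 °C) should give 3-[4-(benzyloxy)-3,5-dimethoxy-2,6-bis(methoxymethoxy)phenyl]-1-[2,4-bis(benzyloxy)-5-methoxyphenyl]-3-hydroxy-2-methoxypropan-1-one F2 as a mixture of racemic diastereomers. Oxidation with Dess–Martin periodinane returns to the route at 18. In this reserve C4 comes from the formamide and not from 17.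

Step 3. The second C–O coupling may remain incomplete, or the phenoxide formed first may enter the cycle as a nucleophile and cause diaryl ether formation. The fallback sets out from 3. Double Miyaura borylation (PdCl2(dppf), bis(pinacolato)diboron, KOAc, 1,4-dioxane, 90 °C) should give 2,2'-[5-(benzyloxy)-4,6-dimethoxy-1,3-phenylene]bis(4,4,5,5-tetramethyl-1,3,2-dioxaborolane) F3. Oxidation with NaOH and H2O2 at 0 °C returns to the route at 4.

Step 5. Deprotonation at the benzylic CH2 of the C7 ether may compete and be followed by Wittig rearrangement, or metalation of the crowded ring may be incomplete. The fallback sets out from 4. Electrophilic iodination at its only free position (I2, NaHCO3, THF/H2O, 0 °C) should give 5-(benzyloxy)-2-iodo-4,6-dimethoxybenzene-1,3-diol F4. Protection with NaH and chloromethyl methyl ether returns to the route at 7.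

Step 10. The aryllithium may be quenched by proton transfer, either from a benzylic position on warming or from the CH2 of the amide, which would return the debrominated arene. The fallback sets out from 12 and uses a Friedel–Crafts acylation with methoxyacetyl chloride and SnCl4 in CH2Cl2 at −40 °C. It should take place at the same doubly activated position and returns to the route at 16 without any new intermediate.

Step 13. The C2–C3 double bond may be over-reduced, or cleavage of the C7 benzyl ether between two methoxy groups may be slow, with air oxidation of the polyphenol during a prolonged reaction. The fallback sets out from 21 and replaces hydrogenolysis by Lewis-acid debenzylation with BCl3 and pentamethylbenzene as cation scavenger in CH2Cl2 at −78 °C. At that temperature the methyl ethers should remain, and the route is rejoined at 22.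

## Further compounds

F1 | step 11 | 4-(benzyloxy)-3,5-dimethoxy-2,6-bis(methoxymethoxy)benzaldehyde | COCOc1c(C=O)c(OCOC)c(OC)c(OCc2ccccc2)c1OC
F2 | step 11 | 3-[4-(benzyloxy)-3,5-dimethoxy-2,6-bis(methoxymethoxy)phenyl]-1-[2,4-bis(benzyloxy)-5-methoxyphenyl]-3-hydroxy-2-methoxypropan-1-one (mixture of racemic diastereomers) | COC(C(O)c1c(OCOC)c(OC)c(OCc2ccccc2)c(OC)c1OCOC)C(=O)c1cc(OC)c(OCc2ccccc2)cc1OCc1ccccc1
F3 | step 3 | 2,2'-[5-(benzyloxy)-4,6-dimethoxy-1,3-phenylene]bis(4,4,5,5-tetramethyl-1,3,2-dioxaborolane) | COc1c(B2OC(C)(C)C(C)(C)O2)cc(B2OC(C)(C)C(C)(C)O2)c(OC)c1OCc1ccccc1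
F4 | step 5 | 5-(benzyloxy)-2-iodo-4,6-dimethoxybenzene-1,3-diol | COc1c(O)c(I)c(O)c(OC)c1OCc1ccccc1
F0 | step 10 | none | none
F0 | step 13 | none | none
A1 | alternative 1 | 2-[2,4-bis(benzyloxy)-5-methoxyphenyl]-7-tert-butoxy-5,8-dihydroxy-3,6-dimethoxy-4H-chromen-4-one | COc1cc(-c2oc3c(O)c(OC(C)(C)C)c(OC)c(O)c3c(=O)c2OC)c(OCc2ccccc2)cc1OCc1ccccc1
A2 | alternative 1 | racemic 2-[2,4-bis(benzyloxy)-5-methoxyphenyl]-5-(3-tert-butoxy-1-hydroxy-2-methoxy-4-oxocyclobut-2-en-1-yl)-3-methoxy-4H-pyran-4-one | COC1=C(OC(C)(C)C)C(=O)C1(O)c1coc(-c2cc(OC)c(OCc3ccccc3)cc2OCc2ccccc2)c(OC)c1=O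
A3 | alternative 1 | 3-tert-butoxy-4-methoxycyclobut-3-ene-1,2-dione | COC1=C(OC(C)(C)C)C(=O)C1=O
A4 | alternative 2 | 5,7-bis(benzyloxy)-2-[2,4-bis(benzyloxy)-5-methoxyphenyl]-3,6-dimethoxy-4H-chromen-4-one | COc1c(-c2cc(OC)c(OCc3ccccc3)cc2OCc2ccccc2)oc2cc(OCc3ccccc3)c(OC)c(OCc3ccccc3)c2c1=O
A5 | alternative 2 | 3,5-bis(benzyloxy)-4-methoxy-2-(trimethylsilyl)phenyl trifluoromethanesulfonate | COc1c(OCc2ccccc2)cc(OS(=O)(=O)C(F)(F)F)c([Si](C)(C)C)c1OCc1ccccc1
A6 | alternative 2 | caesium 3-[2,4-bis(benzyloxy)-5-methoxyphenyl]-2,3-dimethoxyprop-2-enoate (double-bond geometry left open) | COC(=C(OC)C(=O)[O-])c1cc(OC)c(OCc2ccccc2)cc1OCc1ccccc1.[Cs+]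
A7 | alternative 3 | 7-(benzyloxy)-2-[2,4-bis(benzyloxy)-5-methoxyphenyl]-5-bromo-3,6,8-trimethoxy-4H-chromen-4-one | COc1c(-c2cc(OC)c(OCc3ccccc3)cc2OCc2ccccc2)oc2c(OC)c(OCc3ccccc3)c(OC)c(Br)c2c1=O
A8 | alternative 3 | racemic 1-[4-(benzyloxy)-2,6-dibromo-3,5-dimethoxyphenyl]-3-[2,4-bis(benzyloxy)-5-methoxyphenyl]-2-methoxypropane-1,3-dione | COC(C(=O)c1c(Br)c(OC)c(OCc2ccccc2)c(OC)c1Br)C(=O)c1cc(OC)c(OCc2ccccc2)cc1OCc1ccccc1
A9 | alternative 3 | 4-(benzyloxy)-2,6-dibromo-3,5-dimethoxybenzoyl chloride | COc1c(Br)c(C(Cl)=O)c(Br)c(OC)c1OCc1ccccc1
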